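**Retrosynthetic overview**

1. Agehoustin C is traced back, through benzyl hydrogenolysis and 2'-O-methylation, to a 2'-hydroxy-3'-benzyloxy flavone. Its ring B is cut at C5'–C6', C1'–C2' and C2'–C3' into a 2-ethynylchromone (rings A and C), an alkenyl(methoxy)carbene chromium complex and one carbon monoxide (Dötz benzannulation).
2. Feature used: in ring B the oxygens on C2' and C5' are para, C1' carries ring C and C6' carries the only hydrogen, so ring B is a 2-substituted 4-methoxyphenol. The C5'-OMe comes from the carbene carbon, the C4'-OMe and C3'-OBn from the alkene, and the C2'-OH from CO, so the 3'-oxygen stays distinct from its methylated neighbours.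
3. Alkyne: 3,4,5-trimethoxyphenol is taken to the ring A 2-hydroxy-3,4,5,6-tetramethoxyacetophenone (acetylation, bromination, methoxylation). Claisen condensation with diethyl oxalate and cyclodehydration close ring C, then ester → alcohol → aldehyde → alkyne.
4. Carbene: methyl methoxyacetate → formylation/O-benzylation → acid → acid chloride → Na2Cr(CO)5, then MeOTf.
5. Ring order: ring A is bought, ring C is closed in step 4, ring B is closed last in step 12.

Key step: step 12

Assumption (chemistry): the O-benzylation in step 8 should give mainly the (Z)-acrylate, with benzyloxy trans to the ester, as O-alkylations of alpha-substituted formyl ester enolates usually do; any (E) isomer is removed at the ester stage. Ring B is numbered C1'–C6', with C1' bonded to C2 of the pyranone ring C.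

**Route**

Step 1
Reactants: 1 3,4,5-trimethoxyphenol
Product: 2 1-(6-hydroxy-2,3,4-trimethoxyphenyl)ethan-1-one
Conditions: AcOH, BF3·OEt2, 90 °C; then H2O
Reagents that add atoms: acetic acid, CC(=O)O
Why: BF3-promoted Friedel–Crafts (Fries-type) C-acetylation of the symmetric phenol goes ortho to the hydroxyl, where both free ring positions are equivalent, and the chelated, deactivated monoketone is not acylated again.

Step 2
Reactants: 2 1-(6-hydroxy-2,3,4-trimethoxyphenyl)ethan-1-one
Product: 3 1-(3-bromo-2-hydroxy-4,5,6-trimethoxyphenyl)ethan-1-one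
Conditions: NBS, MeCN, 0 °C → rt
Reagents that add atoms: N-bromosuccinimide, O=C1CCC(=O)N1Br
Why: Electrophilic aromatic bromination takes the single free ring position, which is ortho to the phenol and activated by the methoxy groups, faster than the methyl ketone enolises.

Step 3
Reactants: 3 1-(3-bromo-2-hydroxy-4,5,6-trimethoxyphenyl)ethan-1-one
Product: 4 1-(2-hydroxy-3,4,5,6-tetramethoxyphenyl)ethan-1-one
Conditions: NaOMe, CuBr (cat.), MeOH/DMF, 110 °C; then aq. HCl
Reagents that add atoms: sodium methoxide, [Na+].[O-]C
Why: Copper-catalysed Ullmann-type methoxylation of an ortho-bromophenol, the reaction type that converts 5-bromovanillin into syringaldehyde, replaces bromide by methoxide while the phenoxide form of the substrate keeps the acetyl group from condensing.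

Step 4
Reactants: 4 1-(2-hydroxy-3,4,5,6-tetramethoxyphenyl)ethan-1-one; 5 diethyl oxalate
Product: 7 ethyl 5,6,7,8-tetramethoxy-4-oxo-4H-chromene-2-carboxylate, via diketo ester 6 (not isolated)
Conditions: NaOEt, EtOH, reflux; then conc. HCl, EtOH, reflux
Reagents that add atoms: none
Why: Claisen condensation of the methyl ketone enolate with non-enolisable diethyl oxalate, followed by acid-catalysed cyclodehydration of the 2-hydroxyaryl diketo ester, is the standard chromone-2-carboxylate synthesis and closes ring C without touching the aryl methyl ethers.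

Step 5
Reactants: 7 ethyl 5,6,7,8-tetramethoxy-4-oxo-4H-chromene-2-carboxylate
Product: 8 2-(hydroxymethyl)-5,6,7,8-tetramethoxy-4H-chromen-4-one
Conditions: NaBH4, MeOH/THF, 0 °C
Reagents that add atoms: none
Why: Chemoselective borohydride reduction: the ester on the electron-poor C2 beside the ring oxygen is activated and is reduced at 0 °C, whereas the C4 carbonyl is a deactivated vinylogous ester and the C2=C3 bond is not attacked.

Step 6
Reactants: 8 2-(hydroxymethyl)-5,6,7,8-tetramethoxy-4H-chromen-4-one
Product: 9 5,6,7,8-tetramethoxy-4-oxo-4H-chromene-2-carbaldehyde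
Conditions: Dess–Martin periodinane, CH2Cl2, rt
Reagents that add atoms: none
Why: Dess–Martin oxidation of the allylic-type primary alcohol stops at the aldehyde under neutral, non-aqueous conditions that leave the pyranone untouched.

Step 7
Reactants: 9 5,6,7,8-tetramethoxy-4-oxo-4H-chromene-2-carbaldehyde
Product: 10 2-ethynyl-5,6,7,8-tetramethoxy-4H-chromen-4-one
Conditions: dimethyl (1-diazo-2-oxopropyl)phosphonate, K2CO3, MeOH/THF, 0 °C
Reagents that add atoms: dimethyl (1-diazo-2-oxopropyl)phosphonate, COP(=O)(OC)C(=[N+]=[N-])C(C)=O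
Why: Seyferth–Gilbert homologation with the Ohira–Bestmann reagent converts the non-enolisable aldehyde into the terminal alkyne under mild carbonate conditions, and low temperature with a short reaction time should limit methoxide addition to the pyranone or to the new enyne.

Step 8
Reactants: 11 methyl methoxyacetate
Product: 13 methyl (Z)-3-(benzyloxy)-2-methoxyprop-2-enoate, via sodium formyl enolate 12 (not isolated)
Conditions: HCO2Me, NaH, THF, 0 °C → rt; then BnBr, DMF, rt
Reagents that add atoms: methyl formate, COC=O; benzyl bromide, BrCc1ccccc1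
Why: Crossed Claisen formylation with non-enolisable methyl formate gives the delocalised formyl enolate, which in DMF is alkylated on oxygen as in beta-alkoxyacrylate syntheses, and should place the benzyloxy group trans to the ester (Z by the CIP rules).

Step 9
Reactants: 13 methyl (Z)-3-(benzyloxy)-2-methoxyprop-2-enoate
Product: 14 (Z)-3-(benzyloxy)-2-methoxyprop-2-enoic acid
Conditions: LiOH, THF/H2O, rt; then 1 M HCl to pH 3, 0 °C
Reagents that add atoms: lithium hydroxide (hydroxide oxygen), [Li+].[OH-]
Why: Ester saponification, as used to make 3-alkoxyacrylic acids from their esters, leaves the vinylogous carbonate intact if the acidification is cold and brief.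

Step 10
Reactants: 14 (Z)-3-(benzyloxy)-2-methoxyprop-2-enoic acid
Product: 15 (Z)-3-(benzyloxy)-2-methoxyprop-2-enoyl chloride
Conditions: (COCl)2, DMF (cat.), CH2Cl2, 0 °C → rt; used crude
Reagents that add atoms: oxalyl chloride, O=C(Cl)C(Cl)=O
Why: Acid chloride formation through the Vilsmeier-type chloroiminium catalyst is fast at 0 °C, and 3-alkoxyacryloyl chlorides of this kind are stable enough to be used without purification.

Step 11
Reactants: 15 (Z)-3-(benzyloxy)-2-methoxyprop-2-enoyl chloride; 16 chromium hexacarbonyl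
Product: 19 pentacarbonyl[(Z)-3-(benzyloxy)-1,2-dimethoxyprop-2-en-1-ylidene]chromium, via Na2Cr(CO)5 17 (not isolated), via sodium acylchromate 18 (not isolated)
Conditions: Cr(CO)6, NaC10H8 (sodium naphthalenide, 2 equiv), THF, −78 °C; then 15, −78 → 0 °C; evaporate; MeOTf, CH2Cl2, 0 °C
Reagents that add atoms: methyl trifluoromethanesulfonate, COS(=O)(=O)C(F)(F)F
Why: Acylation of the pentacarbonylchromate dianion by an acid chloride and O-methylation of the resulting acylchromate is the acyl-electrophile route to Fischer carbenes, chosen because a vinyllithium with lithium anti to the beta-benzyloxy group would eliminate benzyloxide.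

Step 12
Reactants: 10 2-ethynyl-5,6,7,8-tetramethoxy-4H-chromen-4-one; 19 pentacarbonyl[(Z)-3-(benzyloxy)-1,2-dimethoxyprop-2-en-1-ylidene]chromium
Product: 21 2-[3-(benzyloxy)-2-hydroxy-4,5-dimethoxyphenyl]-5,6,7,8-tetramethoxy-4H-chromen-4-one, via arene tricarbonylchromium complex 20 (not isolated)
Conditions: THF (0.3 M, degassed), 50 °C, Ar; then air, MeCN, rt
Reagents that add atoms: none
Why: Thermal loss of one CO from 19 frees a site for the alkyne, which inserts into the chromium–carbene bond with the carbene carbon bonding to the unsubstituted terminus (C5'–C6'), and CO insertion then gives a chromium-bound dienylketene (C1'–C2'). Ring B closes by 6π-electrocyclisation of that dienylketene onto the benzyloxy-bearing alkene carbon (C2'–C3'), and enolisation of the cyclohexadienone gives the 2'-phenol as its Cr(CO)3 complex 20, from which air releases 21. This is the Dötz benzannulation of an alkenyl(methoxy)carbene chromium complex with a terminal alkyne, known for alpha-alkoxyalkenyl complexes and applied here to a more donor-rich carbene and a conjugated alkyne. No stereocentre is formed. The regiochemistry needed, with the chromone-bearing carbon next to the CO-derived C2', follows from the steric difference between hydrogen and the chromonyl group at the alkyne, the normal outcome for terminal alkynes. Phenol formation rather than cyclopentannulation should be favoured by chromium, by an alkenyl carbene whose beta-hydrogen points inward (Z alkene), by an ether solvent and by high alkyne concentration, while the trisubstituted push–pull C2=C3 bond of ring C is too hindered to compete for the carbene.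

Step 13
Reactants: 21 2-[3-(benzyloxy)-2-hydroxy-4,5-dimethoxyphenyl]-5,6,7,8-tetramethoxy-4H-chromen-4-one
Product: 22 2-[3-(benzyloxy)-2,4,5-trimethoxyphenyl]-5,6,7,8-tetramethoxy-4H-chromen-4-one
Conditions: MeI, K2CO3, DMF, rt
Reagents that add atoms: iodomethane, CI
Why: Williamson O-methylation of the only free phenol; the chromone and the benzyl ether are inert to carbonate and methyl iodide.

Step 14
Reactants: 22 2-[3-(benzyloxy)-2,4,5-trimethoxyphenyl]-5,6,7,8-tetramethoxy-4H-chromen-4-one
Product: 23 Agehoustin C, 2-(3-hydroxy-2,4,5-trimethoxyphenyl)-5,6,7,8-tetramethoxy-4H-chromen-4-one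
Conditions: H2 (1 atm), 10% Pd/C, EtOAc/MeOH, rt
Reagents that add atoms: none
Why: Catalytic hydrogenolysis cleaves the benzyl ether selectively, since the methyl ethers are inert and the conjugated, trisubstituted C2=C3 bond of a flavone is not reduced at atmospheric pressure.

**Compound list**

1 | 3,4,5-trimethoxyphenol | COc1cc(O)cc(OC)c1OC | starting material
2 | 1-(6-hydroxy-2,3,4-trimethoxyphenyl)ethan-1-one | CC(=O)c1c(O)cc(OC)c(OC)c1OC | intermediate
3 | 1-(3-bromo-2-hydroxy-4,5,6-trimethoxyphenyl)ethan-1-one | CC(=O)c1c(O)c(Br)c(OC)c(OC)c1OC | intermediate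
4 | 1-(2-hydroxy-3,4,5,6-tetramethoxyphenyl)ethan-1-one | CC(=O)c1c(O)c(OC)c(OC)c(OC)c1OC | intermediate
5 | diethyl oxalate | CCOC(=O)C(=O)OCC | starting material
6 | ethyl 4-(2-hydroxy-3,4,5,6-tetramethoxyphenyl)-2,4-dioxobutanoate (formed as its sodium enolate) | CCOC(=O)C(=O)CC(=O)c1c(O)c(OC)c(OC)c(OC)c1OC | intermediate
7 | ethyl 5,6,7,8-tetramethoxy-4-oxo-4H-chromene-2-carboxylate | CCOC(=O)c1cc(=O)c2c(OC)c(OC)c(OC)c(OC)c2o1 | intermediate
8 | 2-(hydroxymethyl)-5,6,7,8-tetramethoxy-4H-chromen-4-one | OCc1cc(=O)c2c(OC)c(OC)c(OC)c(OC)c2o1 | intermediate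
9 | 5,6,7,8-tetramethoxy-4-oxo-4H-chromene-2-carbaldehyde | O=Cc1cc(=O)c2c(OC)c(OC)c(OC)c(OC)c2o1 | intermediate
10 | 2-ethynyl-5,6,7,8-tetramethoxy-4H-chromen-4-one | C#Cc1cc(=O)c2c(OC)c(OC)c(OC)c(OC)c2o1 | intermediate
11 | methyl methoxyacetate | COCC(=O)OC | starting material
12 | sodium enolate of methyl 2-methoxy-3-oxopropanoate (delocalised, geometry not fixed) | [Na+].[O-]C=C(OC)C(=O)OC | intermediate
13 | methyl (Z)-3-(benzyloxy)-2-methoxyprop-2-enoate | COC(=O)/C(OC)=C/OCc1ccccc1 | intermediate
14 | (Z)-3-(benzyloxy)-2-methoxyprop-2-enoic acid | OC(=O)/C(OC)=C/OCc1ccccc1 | intermediate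
15 | (Z)-3-(benzyloxy)-2-methoxyprop-2-enoyl chloride | ClC(=O)/C(OC)=C/OCc1ccccc1 | intermediate
16 | chromium hexacarbonyl | O=C=[Cr](=C=O)(=C=O)(=C=O)(=C=O)=C=O | starting material
17 | disodium pentacarbonylchromate, Na2Cr(CO)5 | [Na+].[Na+].O=C=[Cr-2](=C=O)(=C=O)(=C=O)=C=O | intermediate
18 | sodium pentacarbonyl[(Z)-3-(benzyloxy)-2-methoxyprop-2-enoyl]chromate | [Na+].[O-]C(=[Cr](=C=O)(=C=O)(=C=O)(=C=O)=C=O)/C(OC)=C/OCc1ccccc1 | intermediate
19 | pentacarbonyl[(Z)-3-(benzyloxy)-1,2-dimethoxyprop-2-en-1-ylidene]chromium | COC(=[Cr](=C=O)(=C=O)(=C=O)(=C=O)=C=O)/C(OC)=C/OCc1ccccc1 | intermediate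
20 | tricarbonylchromium complex of 21, bound eta-6 to ring B (the Cr(CO)3 unit is written as a separate fragment) | COc1cc(-c2cc(=O)c3c(OC)c(OC)c(OC)c(OC)c3o2)c(O)c(OCc2ccccc2)c1OC.O=C=[Cr](=C=O)=C=O | intermediate
21 | 2-[3-(benzyloxy)-2-hydroxy-4,5-dimethoxyphenyl]-5,6,7,8-tetramethoxy-4H-chromen-4-one | COc1cc(-c2cc(=O)c3c(OC)c(OC)c(OC)c(OC)c3o2)c(O)c(OCc2ccccc2)c1OC | intermediate
22 | 2-[3-(benzyloxy)-2,4,5-trimethoxyphenyl]-5,6,7,8-tetramethoxy-4H-chromen-4-one | COc1cc(-c2cc(=O)c3c(OC)c(OC)c(OC)c(OC)c3o2)c(OC)c(OCc2ccccc2)c1OC | intermediate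
23 | Agehoustin C, 2-(3-hydroxy-2,4,5-trimethoxyphenyl)-5,6,7,8-tetramethoxy-4H-chromen-4-one | COc1cc(-c2cc(=O)c3c(OC)c(OC)c(OC)c(OC)c3o2)c(OC)c(O)c1OC | target

**Step count and risks**

Total step count: 14. Longest linear sequence: 10 steps (steps 1–7, then 12–14); the carbene branch (steps 8–11) joins at step 12.

Steps most likely to fail:

1. Step 12. Insertion of the electron-poor, conjugated alkyne may be slow enough that the carbene decomposes first, or the alkyne-inserted intermediate may close without taking up CO and give five-membered-ring products. The fallback keeps the benzannulation but gives it an unconjugated alkyne and builds ring C afterwards; it sets out from 19 and 4 and comes back at 22. Carbene 19 is heated with commercial 3,3-diethoxyprop-1-yne (THF, 50 °C, then air) and should give 2-(benzyloxy)-6-(diethoxymethyl)-3,4-dimethoxyphenol F1, with the acetal carbon next to the CO-derived phenol carbon. Methylation (MeI, K2CO3, DMF) should give 3-(benzyloxy)-1-(diethoxymethyl)-2,4,5-trimethoxybenzene F2, and mild acetal hydrolysis (pyridinium tosylate, acetone/H2O) the aldehyde 3-(benzyloxy)-2,4,5-trimethoxybenzaldehyde F3. Claisen–Schmidt condensation of F3 with ketone 4 (KOH, EtOH, rt) should give the chalcone (E)-3-[3-(benzyloxy)-2,4,5-trimethoxyphenyl]-1-(2-hydroxy-3,4,5,6-tetramethoxyphenyl)prop-2-en-1-one F4, and oxidative cyclisation (I2 cat., DMSO, 120 °C) closes ring C to 22. If the fault lies with the carbene rather than the alkyne, the fallback for step 11 supplies F3 without chromium.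

2. Step 11. The strongly reducing dianion may transfer an electron to the enoyl chloride or add to it in conjugate fashion instead of being acylated, or the acid-sensitive enol ether may be lost during O-methylation. The fallback builds ring B by classical arene chemistry; it sets out from 4 and commercial 2,6-dimethoxyphenol and comes back at 22. O-Benzylation (BnBr, K2CO3, DMF) gives 2-(benzyloxy)-1,3-dimethoxybenzene F5. Vilsmeier–Haack formylation (POCl3, DMF) should go para to one methoxy group and ortho to the other, as with 1,2,3-trimethoxybenzene, and give 3-(benzyloxy)-2,4-dimethoxybenzaldehyde F6. Bromination (NBS, DMF) at the position para to the 2-methoxy group should give 3-(benzyloxy)-5-bromo-2,4-dimethoxybenzaldehyde F7, and copper-catalysed methoxylation (NaOMe, CuBr, MeOH/DMF) the aldehyde 3-(benzyloxy)-2,4,5-trimethoxybenzaldehyde F3. Condensation with 4 to the chalcone F4 and I2/DMSO cyclisation then give 22 as above.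

3. Step 7. Methoxide may add to the electrophilic pyranone or to the newly formed conjugated alkyne, or hemiacetal formation at the very electrophilic aldehyde may stall the homologation. The fallback installs the alkyne by cross-coupling instead of homologation; it sets out from 4 and comes back at 10. Condensation of 4 with DMF dimethyl acetal gives the enaminone (E)-3-(dimethylamino)-1-(2-hydroxy-3,4,5,6-tetramethoxyphenyl)prop-2-en-1-one F8, and acid (HCl, CH2Cl2) closes it to 5,6,7,8-tetramethoxy-4H-chromen-4-one F9. Zincation with TMPZnCl·LiCl (THF, rt), expected at C2 (the position beside the ring oxygen, as reported for chromones in the absence of a Lewis acid), followed by I2 should give 2-iodo-5,6,7,8-tetramethoxy-4H-chromen-4-one F10. Sonogashira coupling with trimethylsilylacetylene (Pd(PPh3)2Cl2, CuI, Et3N) should give 5,6,7,8-tetramethoxy-2-[(trimethylsilyl)ethynyl]-4H-chromen-4-one F11, and buffered desilylation (Bu4NF, AcOH, THF, 0 °C) releases 10 without methoxide.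

**Further compounds**

F1 | step 12 | 2-(benzyloxy)-6-(diethoxymethyl)-3,4-dimethoxyphenol | CCOC(OCC)c1cc(OC)c(OC)c(OCc2ccccc2)c1O
F2 | step 12 | 3-(benzyloxy)-1-(diethoxymethyl)-2,4,5-trimethoxybenzene | CCOC(OCC)c1cc(OC)c(OC)c(OCc2ccccc2)c1OC
F3 | step 12 | 3-(benzyloxy)-2,4,5-trimethoxybenzaldehyde | O=Cc1cc(OC)c(OC)c(OCc2ccccc2)c1OC
F4 | step 12 | (E)-3-[3-(benzyloxy)-2,4,5-trimethoxyphenyl]-1-(2-hydroxy-3,4,5,6-tetramethoxyphenyl)prop-2-en-1-one | COc1cc(/C=C/C(=O)c2c(O)c(OC)c(OC)c(OC)c2OC)c(OC)c(OCc2ccccc2)c1OC
F5 | step 11 | 2-(benzyloxy)-1,3-dimethoxybenzene | COc1cccc(OC)c1OCc1ccccc1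
F6 | step 11 | 3-(benzyloxy)-2,4-dimethoxybenzaldehyde | O=Cc1ccc(OC)c(OCc2ccccc2)c1OC
F7 | step 11 | 3-(benzyloxy)-5-bromo-2,4-dimethoxybenzaldehyde | O=Cc1cc(Br)c(OC)c(OCc2ccccc2)c1OC
F8 | step 7 | (E)-3-(dimethylamino)-1-(2-hydroxy-3,4,5,6-tetramethoxyphenyl)prop-2-en-1-one | CN(C)/C=C/C(=O)c1c(O)c(OC)c(OC)c(OC)c1OC
F9 | step 7 | 5,6,7,8-tetramethoxy-4H-chromen-4-one | O=c1ccoc2c1c(OC)c(OC)c(OC)c2OC
F10 | step 7 | 2-iodo-5,6,7,8-tetramethoxy-4H-chromen-4-one | O=c1cc(I)oc2c1c(OC)c(OC)c(OC)c2OC
F11 | step 7 | 5,6,7,8-tetramethoxy-2-[(trimethylsilyl)ethynyl]-4H-chromen-4-one | C[Si](C)(C)C#Cc1cc(=O)c2c(OC)c(OC)c(OC)c(OC)c2o1
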